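## Retrosynthesis
- The flavanone C ring is closed last. An enantioselective intramolecular oxa-Michael addition of a 2'-hydroxychalcone sets C2 (S), and global MOM removal then gives the target.
- The chalcone comes from Claisen–Schmidt condensation of 2'-hydroxy-4',6'-bis(MOM)-3'-lavandulylacetophenone (10) with 2,4-bis(MOM)benzaldehyde (12). Only the 2'-OH is free, so ring O1 forms next to C8 and only the 8-substituted flavanone can result.
- The lavandulyl group is attached by C-alkylation of symmetric 2',4',6'-trihydroxyacetophenone with (S)-lavandulyl bromide. The ring has only one type of C–H site, so there is no regiochemical problem.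
- The lavandulyl stereocenter comes from an Evans alkylation of a 3-methylbut-3-enoyl imide with prenyl bromide, then reductive auxiliary removal and Appel bromination.
- Ring order: the A ring is aromatic from the start and carries the lavandulyl group, and the C ring is formed last.

**Assumption:** the hindered 2'-OH of the lavandulyl acetophenone (flanked by acetyl and lavandulyl) stays free when two MOM groups are installed. The target has lavandulyl carbon R and C2 S. The lavandulyl carbon is labelled S in the CH2OH and CH2Br intermediates (6, 7) and R in the aryl compounds (9–15) only because CIP priorities change; its spatial arrangement is unchanged.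

## Route

**Step 1**
Reactants: 1 (3-methylbut-3-enoic acid); 2 ((S)-4-benzyloxazolidin-2-one)
Product: 3 ((S)-4-benzyl-3-(3-methylbut-3-enoyl)oxazolidin-2-one)
Conditions: PivCl, Et3N, THF, –20 °C; then 2, LiCl, 0 °C to rt
Reagents that add atoms: none (the pivaloyl group leaves as pivalate)
Why: Mixed-anhydride N-acylation attaches the chiral auxiliary without touching the β,γ-alkene, and no stereocenter is formed.

**Step 2**
Reactants: 3; 4 (prenyl bromide, 1-bromo-3-methylbut-2-ene)
Product: 5 ((S)-4-benzyl-3-[(2S)-2-isopropenyl-5-methylhex-4-enoyl]oxazolidin-2-one)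
Conditions: NaHMDS, THF, –78 °C; add 4; –78 to –40 °C; quench with AcOH
Reagents that add atoms: none (4 is a reactant)
Why: In an Evans asymmetric enolate alkylation, the chelated sodium Z-dienolate is attacked by prenyl bromide at the α-carbon from the face opposite the benzyl group, which sets the α-carbon as S.

**Step 3**
Reactants: 5
Product: 6 ((S)-lavandulol, (2S)-5-methyl-2-(prop-1-en-2-yl)hex-4-en-1-ol)
Conditions: LiBH4, MeOH (1 equiv), Et2O, 0 °C
Reagents that add atoms: none (LiBH4 and MeOH supply only hydride and a proton; the alcohol oxygen comes from the imide carbonyl)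
Why: Hydride cleaves the imide (reductive auxiliary removal) to the primary alcohol and releases 2 for recovery, while the α-stereocenter and both alkenes are untouched.

**Step 4**
Reactants: 6
Product: 7 ((S)-lavandulyl bromide, (2S)-1-bromo-5-methyl-2-(prop-1-en-2-yl)hex-4-ene)
Conditions: CBr4, PPh3, CH2Cl2, 0 °C
Reagents that add atoms: carbon tetrabromide, BrC(Br)(Br)Br (supplies Br)
Why: Appel substitution at the primary carbon under neutral conditions leaves the adjacent stereocenter untouched.

**Step 5**
Reactants: 8 (2',4',6'-trihydroxyacetophenone, commercial); 7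
Product: 9 (1-{2,4,6-trihydroxy-3-[(2R)-5-methyl-2-(prop-1-en-2-yl)hex-4-en-1-yl]phenyl}ethanone)
Conditions: 8 (2.5 equiv), KOH (2.5 equiv), cat. NaI, MeOH–H2O, 0 °C to rt, 24 h
Reagents that add atoms: none (7 is a reactant)
Why: In protic solvent the phloroglucinol-type phenoxide is a C-nucleophile, so SN2 C-alkylation occurs at the single ring C–H site, with excess 8 suppressing dialkylation and the remote stereocenter not involved.

**Step 6**
Reactants: 9
Product: 10 (2'-hydroxy-4',6'-bis(methoxymethoxy)-3'-[(2R)-lavandulyl]acetophenone)
Conditions: MOMCl (2.1 equiv), K2CO3, acetone, 0 °C to rt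
Reagents that add atoms: chloromethyl methyl ether, ClCOC (supplies two CH2OCH3 groups)
Why: In this phenol O-alkylation (MOM protection) the unhindered 4'-OH and 6'-OH react, while the 2'-OH, chelated to the ketone and flanked by acetyl and lavandulyl, stays free to become the ring oxygen.

**Step 7**
Reactants: 11 (2,4-dihydroxybenzaldehyde, commercial)
Product: 12 (2,4-bis(methoxymethoxy)benzaldehyde)
Conditions: MOMCl (2.5 equiv), iPr2NEt, CH2Cl2, 0 °C to rt
Reagents that add atoms: chloromethyl methyl ether, ClCOC
Why: MOM protection of both phenols prevents phenoxide formation, which would deactivate the aldehyde under the basic conditions of Step 8.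

**Step 8**
Reactants: 10; 12
Product: 13 ((E)-2'-hydroxychalcone bearing 4',6',2,4-tetra-OMOM and 3'-[(2R)-lavandulyl])
Conditions: 50% aq KOH, EtOH, rt, 48 h; quench with sat. NH4Cl
Reagents that add atoms: none
Why: Claisen–Schmidt condensation gives the thermodynamic E-enone, and the electron-rich, chelated 2'-hydroxychalcone does not cyclize under these conditions, so no racemic flavanone forms.

**Step 9**
Reactants: 13
Product: 14 (tetra-MOM (2S)-8-[(2R)-lavandulyl]flavanone)
Conditions: 10 mol% cinchona-derived bifunctional thiourea (pseudoenantiomer chosen to give 2S), toluene, 25 °C, 4 d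
Reagents that add atoms: none (catalyst)
Why: In an enantioselective intramolecular oxa-Michael addition, the catalyst's tertiary amine activates the phenol and the thiourea binds the enone, so the phenoxide adds to one enone face and sets C2 as S, while the remote lavandulyl center has little influence and is not epimerizable.

**Step 10**
Reactants: 14
Product: 15 (sophoraflavanone G)
Conditions: 2 M HCl, MeOH–THF (1:1), 35 °C, 6 h; neutral work-up
Reagents that add atoms: none (the MOM groups leave as CH2(OMe)2 and formaldehyde-derived by-products, and no reagent atoms remain in the product)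
Why: Acid-catalysed MOM ether cleavage frees all four phenols, and under dilute acid at mild temperature C2 does not epimerize and the ketone, isopropenyl and prenyl alkenes survive.

## Compound list
1 | 3-methylbut-3-enoic acid | C=C(C)CC(=O)O | starting material
2 | (S)-4-benzyloxazolidin-2-one | O=C1N[C@@H](Cc2ccccc2)CO1 | starting material
3 | (S)-4-benzyl-3-(3-methylbut-3-enoyl)oxazolidin-2-one | C=C(C)CC(=O)N1[C@@H](Cc2ccccc2)COC1=O | intermediate
4 | prenyl bromide | CC(C)=CCBr | starting material
5 | (S)-4-benzyl-3-[(2S)-2-isopropenyl-5-methylhex-4-enoyl]oxazolidin-2-one | C=C(C)[C@H](CC=C(C)C)C(=O)N1[C@@H](Cc2ccccc2)COC1=O | intermediate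
6 | (S)-lavandulol | C=C(C)[C@H](CC=C(C)C)CO | intermediate
7 | (S)-lavandulyl bromide | C=C(C)[C@H](CC=C(C)C)CBr | intermediate
8 | 2',4',6'-trihydroxyacetophenone | CC(=O)c1c(O)cc(O)cc1O | starting material
9 | 3'-[(2R)-lavandulyl]-2',4',6'-trihydroxyacetophenone | C=C(C)[C@H](CC=C(C)C)Cc1c(O)cc(O)c(C(C)=O)c1O | intermediate
10 | 2'-hydroxy-4',6'-bis(MOM)-3'-[(2R)-lavandulyl]acetophenone | C=C(C)[C@H](CC=C(C)C)Cc1c(OCOC)cc(OCOC)c(C(C)=O)c1O | intermediate
11 | 2,4-dihydroxybenzaldehyde | O=Cc1ccc(O)cc1O | starting material
12 | 2,4-bis(methoxymethoxy)benzaldehyde | O=Cc1ccc(OCOC)cc1OCOC | intermediate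
13 | (E)-tetra-MOM 2'-hydroxychalcone | C=C(C)[C@H](CC=C(C)C)Cc1c(OCOC)cc(OCOC)c(C(=O)/C=C/c2ccc(OCOC)cc2OCOC)c1O | intermediate
14 | tetra-MOM (2S)-8-[(2R)-lavandulyl]flavanone | C=C(C)[C@H](CC=C(C)C)Cc1c(OCOC)cc(OCOC)c2c1O[C@H](c1ccc(OCOC)cc1OCOC)CC2=O | intermediate
15 | sophoraflavanone G | C=C(C)[C@H](CC=C(C)C)Cc1c(O)cc(O)c2c1O[C@H](c1ccc(O)cc1O)CC2=O | target

**Total steps:** 10 (Step 7 is a parallel branch that makes aldehyde 12).
**Longest linear sequence:** 9 steps (Steps 1, 2, 3, 4, 5, 6, 8, 9, 10).

## Three steps most likely to fail
1. **Step 9, asymmetric oxa-Michael.** The electron-rich, tetra-alkoxy chalcone is a poor acceptor, so conversion and ee may be low. Fallback: cyclize without chiral control (NaOAc, EtOH, reflux) to a roughly 1:1 mixture of the (2S,2''R) and (2R,2''R) flavanones, separate these diastereomers by preparative HPLC, and carry the 2S isomer into Step 10.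
2. **Step 5, C-lavandulylation.** The β-branched bromide is a sluggish SN2 electrophile, and O-alkylation, elimination and dialkylation compete. Fallback: iodinate 8 with NIS to give the single 3'-iodo-2',4',6'-trihydroxyacetophenone, bis-MOM-protect as in Step 6, then Negishi-couple with the lavandulylzinc bromide made from 7 (excess reagent, Pd-PEPPSI-IPr) to give 10. This replaces the direct alkylation with a cross-coupling.
3. **Step 2, Evans alkylation of the β,γ-unsaturated imide.** Possible problems are poor dr, γ-alkylation, or isomerization to the conjugated imide. Fallback: lipase-catalysed kinetic resolution (vinyl acetate) of commercial racemic lavandulol to give (S)-lavandulol (6), replacing Steps 1–3 with a resolution.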